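A percentage point of the substrate charged was the unit of my books, and substrate, the limiting reagent, was what they followed.

| flask | substrate | first nucleophile | second nucleophile | remark | time |
|---|---|---|---|---|---|
| maple | 0.070 M | 1.1 equiv | 0.95 equiv | run made earlier |  |
| alder | 0.11 M | 1.1 equiv | 0.95 equiv | run made earlier |  |
| birch | 0.050 M | 1.1 equiv | 0.47 equiv | run made earlier |  |
| flask | 0.050 M | 1.10 equiv | 0.950 equiv |  | 12 d |

- maple (time / d: other capture product / %, target / %): 1.25: 23.5, 55.1; 2.08: 23.7, 45.1; 3.00: 23.6, 39.5; 5.00: 23.9, 33.1; 8.00: 23.1, 31.3; 15.0: 24.5, 31.0
- alder (time / d: other capture product / %, target / %): 1.25: 22.7, 54.4; 2.08: 23.9, 45.1; 3.00: 23.6, 39.2; 5.00: 24.1, 33.8; 8.00: 22.8, 30.6; 15.0: 24.3, 30.2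
- birch (time / d: other capture product / %, target / %): 1.25: 13.2, 62.0; 2.00: 14.7, 50.9; 4.00: 14.3, 40.0; 8.00: 14.4, 34.1; 15.0: 14.9, 34.7

(readings scatter by 0.5 percentage points)

- the analysis behind the earlier runs scatters by 0.5 percentage points, standard deviation

- ratio of other capture product to target at 30 min
- ratio of other capture product to target at 10 h
- ratio of other capture product to target at 12 d

The first entry was other capture product. Maple and alder differed in concentration but shared their equivalents, and both stayed flat from the first reading, so I entered their late mean, 23.8%, for the new flask, which has those equivalents. Taking the substrate as fully consumed, the remainder was 76.2%. Late target as a fraction of each run's own remainder came to 0.411 in maple, 0.399 in alder and 0.408 in birch, although birch had half the second nucleophile. Their mean, 0.406, I called the plateau share.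

That entry belongs to the plateau, so I counted half-lives. Maple's target excess over its last reading gave a half-life of 1.16 d, and 12 d held 10.3 of them. The books closed with target at 30.9% and a ratio of 0.769. The share said nothing about 10 h, which is shorter than one half-life, or about 30 min.

The forecast gave 0.22 at 30 min, 0.335 at 10 h and 0.77 at 12 d, with the ratio “rising to 0.31 on completion if no target is lost” and climbing further as target fell.

The flask gave 0.325 at 30 min, where the forecast was low, then 0.361 at 10 h and 0.785 at 12 d, where the forecast was within tolerance.

    second nucleophile + intermediate → other capture product (k = 0.0270 M⁻¹ s⁻¹)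
    first nucleophile → decomposition product (k = 5.10 × 10⁻⁹ s⁻¹)
    second nucleophile → decomposed reagent (k = 1.40 × 10⁻⁵ s⁻¹)
    substrate → intermediate (k = 4.30 × 10⁻⁵ s⁻¹)
    target ⇌ isomer of the product (K = 1.50, k = 4.30 × 10⁻⁶ s⁻¹)
    first nucleophile + intermediate → target (k = 0.0720 M⁻¹ s⁻¹)

In this flask substrate was down to 1.16% by 1.20 d, with second nucleophile at 15.2% of its charge and other capture product at 23.8%, the amount still there at 12.0 d. Target peaked at 59.2% at 0.743 d, then relaxed towards isomer of the product with a half-life of 1.12 d, reaching 30.5% against 45.6% at 12.0 d, a plateau share of 0.400 after 10.7 half-lives. The neighbour flask with 1.60 equiv of second nucleophile ended at 33.4% other capture product; my share 0.406 turned that into a ratio of 1.24, and that neighbour stood at 1.25.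

(Readings and results are simulated with constants of no real substance.)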